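## Analysis of the target

The target (21) is a branched C15 hydroxy acid chain tied through a ketone to its only ring, a (6R)-4-hydroxy-6-methyl-5,6-dihydro-2H-pyran-2-one (ring atoms rO1, rC2 to rC6). The chain is numbered from the carboxyl carbon: C1 (CO2H), C2 (CH), C3 (CHOH), C4 (CHMe), C5–C6 (ethyl); the substituent on C2 is C1'=C2' (E), C3'H2, C4'(=CH2), C5'H2, C6'H2 and C7'(=O), and C7' is bonded to rC3. There are four stereocentres: C2 (R), C3 (R) and C4 (S) are contiguous, with C2/C3 anti in the aldol sense and C3/C4 in the Felkin (syn) sense, for which methyl versus ethyl at C4 gives almost no substrate bias; rC6 (R) is remote and independent. The two alkenes form a skipped 1,4-diene, C1'=C2'–C3'H2–C4'(=CH2): one alkene is E-disubstituted and sits directly on the stereogenic C2, the other is 1,1-disubstituted. C2–H is both α to the carboxyl group and allylic, so base or a metal hydride can epimerise C2 or pull C1'=C2' into conjugation, and the β-hydroxy acid can dehydrate or undergo retro-aldol cleavage. rC2(=O), rC4(–OH) and C7'(=O) form an enolised, acidic, metal-chelating tricarbonyl, and the doubly allylic C3'H2 is prone to isomerisation. The difficulty is placement, not size: the E-alkene must be put on C2 without ever making an enolate there, the skipped diene must be built with control of regiochemistry and geometry, and the two polar ends call for a late, mild union.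

## Retrosynthetic reasoning

21 ⇒ 10 + 19 (key disconnection). The skipped diene C1'=C2'–C3'H2–C4'(=CH2) is read as the product of an intermolecular Alder-ene reaction. The C3'–C4' bond is cut, one hydrogen of the methylidene carbon is returned to C1', and the E-alkene is moved back to a terminal C2'=C3' allyl group. This gives the terminal alkyne 19 and the α-allyl β-hydroxy acid 10, two halves of nearly equal size that together hold every atom of 21. The cut is made here, and not at C2–C3 or C7'–rC3, because it removes the C2 lability from the whole route: in 10, C2 bears an allyl group and is an ordinary α-alkyl centre, and the β,γ-unsaturated acid appears only in the last, neutral, base-free operation. The forward ruthenium-catalysed coupling (through metallacycle 20) has to give the branched regioisomer and the E geometry, and has to tolerate a free acid, a free alcohol and the enolised tricarbonyl so that no protecting group is needed.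

19 ⇒ 16 + 17. The C7'–rC3 bond is cut. Forward, the enol of 16 is O-acylated with the commercial alkynoic acid 17 by a carbodiimide, and the enol ester 18 rearranges in the same flask by O→C acyl migration. The tricarbonyl is thus installed on a small fragment, where the nucleophilic base never meets the C2/C3/C4 triad.

16 ⇒ 14 ⇒ 11 + 12. The lactone bond rO1–rC2 is opened to the δ-hydroxy β-keto ester 14 (closure runs through acid 15). The rC3–rC4 bond is then cut by a crossed Claisen condensation between the chiral-pool ester 11 and the enolate 13 of 12. rC6 is bought, not made.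

10 ⇒ 9 ⇒ 6 + 7. After ester hydrolysis (9 to 10), the C2–C1' bond is cut. Forward, a Fráter–Seebach allylation of the dianion 8 of β-hydroxy ester 6 with 7 lets the C3 carbinol set C2 anti. No aldol with a labile α-chiral aldehyde is needed.

6 ⇒ 5 ⇒ 1 + 2. The C3 carbinol is traced to ketone 5, so that a catalyst-controlled hydrogenation replaces the unreliable Felkin control from C4. The C2–C3 bond of 5 is cut by a Masamune–Brooks acylation of malonate half-ester 2 with the imidazolide 3 of chiral-pool acid 1 (through 4), which supplies C4.

## Alternatives that were turned down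

Alternative 1: The textbook route. The C7'–rC3 bond would be made last by carbodiimide acylation of 16 with the full seco-acid A1, and the C2–C3 bond of A1 by an anti-selective aldol of the skipped-diene diester A2 (as its C8 enolate) with the aldehyde (S)-2-methylbutanal A3. Enolisation of A2 gives a dienolate that can react at the α or γ carbon and reprotonates towards the conjugated ester. The anti sense would need a stoichiometric auxiliary in place of the simple ester. A3 is volatile, racemises easily and has almost no Felkin bias (methyl versus ethyl). After the aldol, the doubly activated C2–H of A1 has to survive ester differentiation, acylation and a final ester cleavage. A2 still contains the skipped diene, so the hardest part is only moved, at a cost of clearly more steps and two orthogonal carboxyl protections.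

Alternative 2: An sp2–sp3 cross-coupling at C2'–C3'. A Stille coupling would join the E-vinylstannane A4 with the 2-substituted allylic bromide A5 through a π-allylpalladium intermediate. The coupling itself is reasonable (the π-allyl termini are equivalent), but both partners are poor: A4 puts a stannylvinyl group on the labile C2 and would have to come from a deconjugative aldol or from hydrostannation of an α-ethynyl aldol, carrying the epimerisable C2–H through several steps. A5 combines an allylic bromide with an acidic, nucleophilic tricarbonyl enol and would alkylate itself unless protected. The result is two long fragment syntheses and stoichiometric tin for one C–C bond.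

Alternative 3: Olefin cross-metathesis at C1'=C2' between the α-vinyl aldol ester A6 and the 1,4-diene A7. The vinyl group of A6 sits on a branched allylic carbon and is a sluggish metathesis partner. Ruthenium hydrides that form from the alkylidene catalyst isomerise β,γ-unsaturated esters and skipped dienes. E/Z control is only thermodynamic, and A7 can homodimerise. A6 again needs an α-selective dienolate aldol, and A7 already holds the skipped diene, so this cut does not simplify the problem.

Key step: step 8

Assumption: the tricarbonyl of 19 and 21 and the β-keto lactone 16 are written as the 4-hydroxy enol tautomers of the target SMILES; which tautomer is present affects no step.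

## Route

Step 1
Reactants: 1 (S)-2-methylbutanoic acid; 2 potassium ethyl malonate
Product: 5 ethyl (S)-4-methyl-3-oxohexanoate, via acyl imidazolide 3 (not isolated), via acylmalonate half-ester 4 (not isolated)
Conditions: CDI, THF, rt; then 2, MgCl2, Et3N, MeCN/THF, rt → 40 °C; aq. HCl work-up
Reagents that add atoms: none
Why: Masamune–Brooks homologation: the magnesium enolate of the malonate half-ester is C-acylated by imidazolide 3 and the adduct 4 decarboxylates on acidification; the mild conditions should leave the α-stereocentre of 1 intact, and in the product it is shielded because the β-keto ester is held as its C2 enolate; no new stereocentre is formed.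

Step 2
Reactants: 5 ethyl (S)-4-methyl-3-oxohexanoate
Product: 6 ethyl (3S,4S)-3-hydroxy-4-methylhexanoate
Conditions: H2 (10 bar), [RuCl(p-cymene)((R)-BINAP)]Cl (0.5 mol %), EtOH, 50 °C
Reagents that add atoms: none
Why: Noyori asymmetric hydrogenation of a β-keto ester through the ruthenium-chelated keto ester; the ligand, not the weakly biasing C4 centre, should fix C3, and (R)-BINAP is chosen by analogy with its established sense for simple β-keto esters (the descriptor is 3S only because sec-butyl outranks CH2CO2Et); C4 is not flanked by two carbonyls and should not epimerise.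

Step 3
Reactants: 6 ethyl (3S,4S)-3-hydroxy-4-methylhexanoate; 7 allyl bromide
Product: 9 ethyl (2R,3R,4S)-3-hydroxy-4-methyl-2-(prop-2-en-1-yl)hexanoate, via dilithium alkoxide-enolate 8 (not isolated)
Conditions: LDA (2.2 equiv), THF, −78 → −20 °C; then 7, DMPU, −78 → 0 °C; aq. HCl quench
Reagents that add atoms: none
Why: Fráter–Seebach alkylation: the lithium-bridged six-membered alkoxide–enolate chelate 8 should be attacked by 7 on the face opposite the C3 sec-butyl group, which sets C2 anti to the C3 oxygen (2R); the alkoxide protects the hydroxyl in situ and C4 has no acidifying neighbour.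

Step 4
Reactants: 9 ethyl (2R,3R,4S)-3-hydroxy-4-methyl-2-(prop-2-en-1-yl)hexanoate
Product: 10 (2R,3R,4S)-3-hydroxy-4-methyl-2-(prop-2-en-1-yl)hexanoic acid
Conditions: LiOH·H2O, THF/MeOH/H2O, rt → 40 °C; then 1 M HCl to pH 2–3
Reagents that add atoms: lithium hydroxide monohydrate, O.[Li+].[OH-]
Why: Plain saponification; at this stage C2 bears an allyl and not a vinyl group, so hydroxide should neither epimerise nor conjugate it, and retro-aldol of an ester or carboxylate aldol is slow at these temperatures.

Step 5
Reactants: 11 ethyl (R)-3-hydroxybutanoate; 12 tert-butyl acetate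
Product: 14 tert-butyl (R)-5-hydroxy-3-oxohexanoate, via lithium enolate of tert-butyl acetate 13 (not isolated)
Conditions: LDA (3.5 equiv), 12 (3.5 equiv), THF, −78 °C; then 11, −78 → −30 °C; aq. HCl quench to pH 5
Reagents that add atoms: none
Why: Crossed Claisen condensation: excess enolate 13 first deprotonates the hydroxyl of 11 and then adds to the ethyl ester, and the product is protected from over-addition as its β-keto ester enolate; the carbinol stereocentre takes no part.

Step 6
Reactants: 14 tert-butyl (R)-5-hydroxy-3-oxohexanoate
Product: 16 (R)-4-hydroxy-6-methyl-5,6-dihydro-2H-pyran-2-one, via hydroxy keto acid 15 (not isolated)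
Conditions: TFA, CH2Cl2, 0 °C → rt
Reagents that add atoms: none
Why: Acidolysis of the tert-butyl ester and 6-exo-trig lactonisation of the δ-hydroxy β-keto acid 15, which should outrun decarboxylation at room temperature; the C–O bond at rC6 is not broken, so the R configuration is kept.

Step 7
Reactants: 16 (R)-4-hydroxy-6-methyl-5,6-dihydro-2H-pyran-2-one; 17 pent-4-ynoic acid
Product: 19 (R)-4-hydroxy-6-methyl-3-(pent-4-ynoyl)-5,6-dihydro-2H-pyran-2-one, via O-acyl enol ester 18 (not isolated)
Conditions: DCC, DMAP, CH2Cl2, 0 °C → rt
Reagents that add atoms: none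
Why: Steglich-type O-acylation of the acidic enol followed by DMAP-mediated O→C acyl migration (Fries-type, through an acylpyridinium/enolate ion pair) should give the thermodynamically favoured, hydrogen-bonded 3-acyl tricarbonyl; the terminal alkyne is inert.

Step 8
Reactants: 10 (2R,3R,4S)-3-hydroxy-4-methyl-2-(prop-2-en-1-yl)hexanoic acid; 19 (R)-4-hydroxy-6-methyl-3-(pent-4-ynoyl)-5,6-dihydro-2H-pyran-2-one
Product: 21 (2R,3R,4S)-3-hydroxy-2-{(1E)-7-[(6R)-4-hydroxy-6-methyl-2-oxo-5,6-dihydro-2H-pyran-3-yl]-4-methylidene-7-oxohept-1-en-1-yl}-4-methylhexanoic acid (target CNP0221901.1), via ruthenacyclopentene 20 (not isolated)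
Conditions: [CpRu(MeCN)3]PF6 (10 mol %), 19 (1.0 equiv), 10 (1.2 equiv), degassed acetone, rt
Reagents that add atoms: none
Why: Ruthenium-catalysed intermolecular alkene–alkyne coupling (Alder-ene type): the cationic CpRu fragment binds the terminal alkyne of 19 and the monosubstituted alkene of 10, oxidative cyclisation joins the internal alkyne carbon (future C4') to the terminal alkene carbon (future C3') to give ruthenacyclopentene 20, and syn β-hydride elimination from the exocyclic allylic CH2 (future C1') followed by C–H reductive elimination at the former alkyne terminus (future =CH2) releases 21 and the catalyst. The closest known reaction type is the CpRu-catalysed coupling of terminal alkynes with α-olefins to branched 1,4-dienes, run at room temperature under neutral conditions and compatible with free hydroxyl, ketone and ester groups. No ring of the product is closed and no stereocentre is created; the only ring formed is the transient five-membered metallacycle. The step needs branched over linear regiochemistry, which the unbranched CH2CH2 group at the propargylic position of 19 and the monosubstituted alkene of 10 should secure, since the new C–C bond then forms between the less hindered alkene terminus and the substituted alkyne carbon. It needs E geometry at C1'=C2', which is set in the β-hydride elimination from the rotamer that turns the bulky C2 substituent away from the metallacycle, and the site of hydrogen transfer is unambiguous because 10 has a single allylic CH2. C2–H is never touched: C2 is γ to ruthenium in 20 and cannot β-eliminate, and no base is present, so the anti C2/C3 relationship and the 4S centre from steps 2 and 3 and the 6R centre from 11 are carried over unchanged. The di- and 1,1-disubstituted alkenes of 21 are much poorer partners than a terminal alkene, which should protect the product from a second coupling or isomerisation.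

## Compound list

1 | (S)-2-methylbutanoic acid | CC[C@H](C)C(=O)O | starting material
2 | potassium ethyl malonate (potassium 3-ethoxy-3-oxopropanoate) | CCOC(=O)CC(=O)[O-].[K+] | starting material
3 | (S)-1-(1H-imidazol-1-yl)-2-methylbutan-1-one | CC[C@H](C)C(=O)n1ccnc1 | intermediate (not isolated)
4 | (4S)-2-(ethoxycarbonyl)-4-methyl-3-oxohexanoic acid (present as its magnesium chelate; C2 not defined) | CCOC(=O)C(C(=O)O)C(=O)[C@@H](C)CC | intermediate (not isolated)
5 | ethyl (S)-4-methyl-3-oxohexanoate | CCOC(=O)CC(=O)[C@@H](C)CC | intermediate
6 | ethyl (3S,4S)-3-hydroxy-4-methylhexanoate | CCOC(=O)C[C@H](O)[C@@H](C)CC | intermediate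
7 | allyl bromide (3-bromoprop-1-ene) | C=CCBr | starting material
8 | dilithium alkoxide-enolate of 6 (O-lithium cis to C3 in the chelate) | CCO/C([O-])=C/[C@H]([O-])[C@@H](C)CC.[Li+].[Li+] | intermediate (not isolated)
9 | ethyl (2R,3R,4S)-3-hydroxy-4-methyl-2-(prop-2-en-1-yl)hexanoate | CCOC(=O)[C@H](CC=C)[C@H](O)[C@@H](C)CC | intermediate
10 | (2R,3R,4S)-3-hydroxy-4-methyl-2-(prop-2-en-1-yl)hexanoic acid | OC(=O)[C@H](CC=C)[C@H](O)[C@@H](C)CC | intermediate
11 | ethyl (R)-3-hydroxybutanoate | CCOC(=O)C[C@@H](C)O | starting material
12 | tert-butyl acetate | CC(=O)OC(C)(C)C | starting material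
13 | lithium enolate of tert-butyl acetate | C=C([O-])OC(C)(C)C.[Li+] | intermediate (not isolated)
14 | tert-butyl (R)-5-hydroxy-3-oxohexanoate | CC(C)(C)OC(=O)CC(=O)C[C@@H](C)O | intermediate
15 | (R)-5-hydroxy-3-oxohexanoic acid | OC(=O)CC(=O)C[C@@H](C)O | intermediate (not isolated)
16 | (R)-4-hydroxy-6-methyl-5,6-dihydro-2H-pyran-2-one | O=C1C=C(O)C[C@@H](C)O1 | intermediate
17 | pent-4-ynoic acid | C#CCCC(=O)O | starting material
18 | (R)-6-methyl-2-oxo-5,6-dihydro-2H-pyran-4-yl pent-4-ynoate | C#CCCC(=O)OC1=CC(=O)O[C@H](C)C1 | intermediate (not isolated)
19 | (R)-4-hydroxy-6-methyl-3-(pent-4-ynoyl)-5,6-dihydro-2H-pyran-2-one | C#CCCC(=O)C1=C(O)C[C@@H](C)OC1=O | intermediate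
20 | cationic CpRu ruthenacyclopent-2-ene from 10 and 19, hexafluorophosphate (Cp drawn as a separate anion, solvent ligand omitted, ring carbon on Ru not defined) | [cH-]1cccc1.[Ru+2]1C=C(CCC(=O)C2=C(O)C[C@@H](C)OC2=O)CC1C[C@@H](C(=O)O)[C@H](O)[C@@H](C)CC.F[P-](F)(F)(F)(F)F | intermediate (not isolated)
21 | (2R,3R,4S)-3-hydroxy-2-{(1E)-7-[(6R)-4-hydroxy-6-methyl-2-oxo-5,6-dihydro-2H-pyran-3-yl]-4-methylidene-7-oxohept-1-en-1-yl}-4-methylhexanoic acid | C=C(C/C=C/[C@@H](C(=O)O)[C@H](O)[C@@H](C)CC)CCC(=O)C1=C(O)C[C@@H](C)OC1=O | target

## Step count and risk

Total step count: 8. Longest linear sequence: 5 steps (1 → 5 → 6 → 9 → 10 → 21, steps 1, 2, 3, 4 and 8); the second branch (11 → 14 → 16 → 19) has 3 steps before the union.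

Least certain steps:

Step 8 (key step). The most likely failure is sequestration of the cationic ruthenium centre by the acidic, chelating tricarbonyl enol of 19 or by the carboxyl group of 10, which would stall the catalytic cycle. Behind that come erosion of the branched/linear regioselectivity and ruthenium-mediated addition of the acid O–H across the alkyne. The fallback changes the order of bond construction: the union is made on ester-protected partners and the tricarbonyl is attached afterwards. It sets out from 10 (and uses 16 and 17) and comes back at 21. Esterification of 10 with 2-(trimethylsilyl)ethanol (EDC, DMAP, CH2Cl2) should give 2-(trimethylsilyl)ethyl (2R,3R,4S)-3-hydroxy-4-methyl-2-(prop-2-en-1-yl)hexanoate F1, and Fischer esterification of 17 (MeOH, cat. H2SO4) gives methyl pent-4-ynoate F2. The same ruthenium-catalysed Alder-ene coupling is then run between F1 and F2, which carry only ester and hydroxyl groups, and should give the diester 2-(trimethylsilyl)ethyl (2R,3R,4S)-3-hydroxy-2-[(1E)-7-methoxy-4-methylidene-7-oxohept-1-en-1-yl]-4-methylhexanoate F3. In F3 the unhindered methyl ester is cleaved selectively (pig-liver esterase at pH 7, or LiOH, 1 equiv, THF/H2O, 0 °C) to the mono-acid (6E,8R,9R,10S)-9-hydroxy-10-methyl-4-methylidene-8-{[2-(trimethylsilyl)ethoxy]carbonyl}dodec-6-enoic acid F4. Acylation of 16 with F4 under the conditions of step 7 should give 2-(trimethylsilyl)ethyl (2R,3R,4S)-3-hydroxy-2-{(1E)-7-[(6R)-4-hydroxy-6-methyl-2-oxo-5,6-dihydro-2H-pyran-3-yl]-4-methylidene-7-oxohept-1-en-1-yl}-4-methylhexanoate F5. Treatment of F5 with fluoride (TBAF buffered with AcOH, THF, 0 °C) then releases 21.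

Step 3. The hindered dianion may alkylate incompletely, O-allylation or double alkylation may compete, and the anti selectivity may erode if the polar co-solvent breaks up the chelate. The fallback replaces substrate-controlled alkylation by a stereoconvergent enzymatic reduction; it sets out from 5 and comes back at 9. C-Allylation of 5 with 7 (K2CO3, acetone) gives ethyl (4S)-4-methyl-3-oxo-2-(prop-2-en-1-yl)hexanoate F6 as a mixture of C2 epimers. A ketoreductase chosen from a panel for the (2R,3R) anti product (NADPH recycled with isopropanol, pH 7 buffer, 30 °C) then reduces F6 under dynamic kinetic resolution, the C2 epimers interconverting through the enol, and should give 9 directly.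

Step 7. The reaction may stop at the O-acyl stage, or the activated acid may be diverted to the N-acylurea before O→C migration takes place. The fallback builds the ring with the acyl group already in place; it sets out from 17 and 11 and comes back at 19. 17 is condensed with Meldrum's acid (DCC, DMAP, CH2Cl2) to 5-(1-hydroxypent-4-yn-1-ylidene)-2,2-dimethyl-1,3-dioxane-4,6-dione F7. Heating F7 with 11 in toluene releases the acylketene, which acylates the hydroxyl of 11 to give ethyl (3R)-3-[(3-oxohept-6-ynoyl)oxy]butanoate F8. A Lacey–Dieckmann cyclisation of F8 (TBAF, THF, rt) between the active methylene and the ethyl ester should then give 19 without any acyl migration.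

Step 5. The lithium alkoxide of 11 may undergo retro-aldol cleavage or β-elimination, and conversion may be incomplete because alkoxide and product enolate consume base. The fallback makes the same C–C bond intramolecularly; it sets out from 11 and comes back at 16. Acetylation of 11 (Ac2O, pyridine, DMAP) gives ethyl (3R)-3-(acetyloxy)butanoate F9. Dieckmann condensation of F9 through its acetate enolate onto the ethyl ester (LiHMDS, THF, −78 °C) should give 16 directly, bypassing 14.

## Further compounds

F1 | step 8 | 2-(trimethylsilyl)ethyl (2R,3R,4S)-3-hydroxy-4-methyl-2-(prop-2-en-1-yl)hexanoate | C[Si](C)(C)CCOC(=O)[C@H](CC=C)[C@H](O)[C@@H](C)CC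
F2 | step 8 | methyl pent-4-ynoate | C#CCCC(=O)OC
F3 | step 8 | 2-(trimethylsilyl)ethyl (2R,3R,4S)-3-hydroxy-2-[(1E)-7-methoxy-4-methylidene-7-oxohept-1-en-1-yl]-4-methylhexanoate | COC(=O)CCC(=C)C/C=C/[C@@H](C(=O)OCC[Si](C)(C)C)[C@H](O)[C@@H](C)CC
F4 | step 8 | (6E,8R,9R,10S)-9-hydroxy-10-methyl-4-methylidene-8-{[2-(trimethylsilyl)ethoxy]carbonyl}dodec-6-enoic acid | OC(=O)CCC(=C)C/C=C/[C@@H](C(=O)OCC[Si](C)(C)C)[C@H](O)[C@@H](C)CC
F5 | step 8 | 2-(trimethylsilyl)ethyl (2R,3R,4S)-3-hydroxy-2-{(1E)-7-[(6R)-4-hydroxy-6-methyl-2-oxo-5,6-dihydro-2H-pyran-3-yl]-4-methylidene-7-oxohept-1-en-1-yl}-4-methylhexanoate | C=C(C/C=C/[C@@H](C(=O)OCC[Si](C)(C)C)[C@H](O)[C@@H](C)CC)CCC(=O)C1=C(O)C[C@@H](C)OC1=O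
F6 | step 3 | ethyl (4S)-4-methyl-3-oxo-2-(prop-2-en-1-yl)hexanoate (C2 epimers) | CCOC(=O)C(CC=C)C(=O)[C@@H](C)CC
F7 | step 7 | 5-(1-hydroxypent-4-yn-1-ylidene)-2,2-dimethyl-1,3-dioxane-4,6-dione | C#CCCC(O)=C1C(=O)OC(C)(C)OC1=O
F8 | step 7 | ethyl (3R)-3-[(3-oxohept-6-ynoyl)oxy]butanoate | C#CCCC(=O)CC(=O)O[C@H](C)CC(=O)OCC
F9 | step 5 | ethyl (3R)-3-(acetyloxy)butanoate | CCOC(=O)C[C@@H](C)OC(C)=O
A1 | alternative 1 | (6E,8R,9R,10S)-8-(ethoxycarbonyl)-9-hydroxy-10-methyl-4-methylidenedodec-6-enoic acid | OC(=O)CCC(=C)C/C=C/[C@@H](C(=O)OCC)[C@H](O)[C@@H](C)CC
A2 | alternative 1 | 1-tert-butyl 9-ethyl (6E)-4-methylidenenon-6-enedioate | CCOC(=O)C/C=C/CC(=C)CCC(=O)OC(C)(C)C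
A3 | alternative 1 | (S)-2-methylbutanal | CC[C@H](C)C=O
A4 | alternative 2 | ethyl (2R,3R,4S)-3-hydroxy-4-methyl-2-[(E)-2-(tributylstannyl)ethenyl]hexanoate | CCOC(=O)[C@H](/C=C/[Sn](CCCC)(CCCC)CCCC)[C@H](O)[C@@H](C)CC
A5 | alternative 2 | (R)-3-[4-(bromomethyl)pent-4-enoyl]-4-hydroxy-6-methyl-5,6-dihydro-2H-pyran-2-one | C=C(CBr)CCC(=O)C1=C(O)C[C@@H](C)OC1=O
A6 | alternative 3 | ethyl (2R,3R,4S)-2-ethenyl-3-hydroxy-4-methylhexanoate | CCOC(=O)[C@H](C=C)[C@H](O)[C@@H](C)CC
A7 | alternative 3 | (R)-4-hydroxy-6-methyl-3-(4-methylidenehept-6-enoyl)-5,6-dihydro-2H-pyran-2-one | C=CCC(=C)CCC(=O)C1=C(O)C[C@@H](C)OC1=O
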